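**Plan** (carotenoid numbering; primed atoms belong to the ε half)

- Cuts, in retrosynthetic order: the two palmitate C–O bonds; C14–C15 (Suzuki–Miyaura); C14'–C15' together with C13'–CH3 (key step); C10'–C11' together with C9'–CH3 (same chemistry one cycle earlier); in the epoxy half C11=C12 and C7=C8 (two Horner–Wadsworth–Emmons reactions), C6–C7 (carbonylation) and the oxirane C–O bonds.
- Forward: the ε-ring chain grows C13 → C18 → C21 by two methylalumination/Negishi cycles and the epoxy-ring chain grows C10 → C15 → C19 by olefination. The halves are joined at C14–C15, then desilylated and palmitoylated; the only ring made is the oxirane, both carbocycles are bought.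
- Enabling feature: C13' carries a methyl group on a trisubstituted E-alkene while the neighbouring C15'=C15 alkene is unbranched. C13'(Me)=C14' is therefore what syn addition of CH3 and a metal to the terminal C13'≡C14' alkyne of the ε-ring trienyne gives, and the metal on C14' is the handle for C14'–C15'.
- Stereochemistry: C3'/C6' trans from hydride delivery to the 3'-ketone, then lipase resolution; C3 from (4R,6R)-actinol; C5/C6 from D-(−)-tartrate-controlled Sharpless epoxidation; E-alkenes from syn carbometalation, stereoretentive couplings and E-selective olefinations.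

Key step: step 12

Remark: (4R,6R)-actinol 24 is taken as a purchasable chiral-pool ketone (the usual building block for 3-hydroxy carotenoid end groups).

**Part A – ε half**

Step 1
Reactants: 1 (E)-α-ionone (racemic)
Product: 2 α-ionone ethylene ketal (racemic)
Conditions: HO(CH2)2OH, HC(OMe)3, p-TsOH·H2O (cat.), 25 °C
Reagents that add atoms: ethylene glycol (OCCO)
Why: Acid-catalysed acetalisation (dioxolane formation) with the orthoformate as water scavenger masks the side-chain ketone so that the ring can be oxidised and reduced selectively, and no stereocentre is touched.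

Step 2
Reactants: 2 α-ionone ethylene ketal (racemic)
Product: 3 3-oxo-α-ionone ethylene ketal (racemic)
Conditions: t-BuOOH (70% aq.), NaOCl (aq.), K2CO3, MeCN, −5 → 0 °C
Reagents that add atoms: tert-butyl hydroperoxide (CC(C)(C)OO)
Why: Radical allylic oxidation by tert-butylperoxyl radicals converts the only unhindered secondary allylic CH2 (C3', next to the trisubstituted C4'=C5' bond) into the enone carbonyl, the tertiary C6'–H being shielded by the gem-dimethyl group and the C5' methyl group.

Step 3
Reactants: 3 3-oxo-α-ionone ethylene ketal (racemic)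
Product: 4 trans-3-hydroxy-α-ionone ethylene ketal (racemic)
Conditions: K[(s-Bu)3BH], THF, −78 °C; H2O
Reagents that add atoms: none
Why: 1,2-Reduction of the β,β-disubstituted cyclohexenone by a bulky trialkylborohydride should deliver hydride anti to the pseudoaxial C1' methyl group of the half-chair that keeps the C6' side chain pseudoaxial, which places the new C3' hydroxyl trans to the side chain (relative configuration only, racemic).

Step 4
Reactants: 4 trans-3-hydroxy-α-ionone ethylene ketal (racemic)
Product: 5 (3R,6R)-3-hydroxy-α-ionone ethylene ketal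
Conditions: lipase PS (Burkholderia cepacia), vinyl acetate, t-BuOMe, 30 °C, run slightly past half conversion; chromatography
Reagents that add atoms: none
Why: Lipase-catalysed enantioselective transesterification (kinetic resolution) is expected to acetylate the (3S,6S) enantiomer, whose carbinol matches the fast-reacting spatial type of 3-hydroxy β-ring alcohols, and to leave the (3R,6R) alcohol untouched, which sets the absolute configuration at C3' and C6'.

Step 5
Reactants: 5 (3R,6R)-3-hydroxy-α-ionone ethylene ketal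
Product: 6 (3R,6R)-3-(tert-butyldimethylsilyloxy)-α-ionone ethylene ketal
Conditions: TBSCl, imidazole, DMF, 25 °C
Reagents that add atoms: tert-butyldimethylsilyl chloride (CC(C)(C)[Si](C)(C)Cl)
Why: Standard silylation of a secondary allylic alcohol gives an ether that tolerates the amide bases, alanes and palladium chemistry that follow.

Step 6
Reactants: 6 (3R,6R)-3-(tert-butyldimethylsilyloxy)-α-ionone ethylene ketal
Product: 7 (3R,6R)-3-(tert-butyldimethylsilyloxy)-α-ionone
Conditions: PPTS (cat.), acetone/H2O, 25 °C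
Reagents that add atoms: water (O)
Why: Mild acid-catalysed acetal hydrolysis unmasks the enone through an allyl-stabilised oxocarbenium ion under conditions that leave the secondary silyl ether intact.

Step 7
Reactants: 7 (3R,6R)-3-(tert-butyldimethylsilyloxy)-α-ionone
Product: 9 C13 silyloxy enyne, via enol phosphate 8 (not isolated)
Conditions: LiN(i-Pr)2 (1.1 equiv), THF, −78 °C; ClP(O)(OEt)2, −78 → 25 °C; LiN(i-Pr)2 (2.2 equiv), −78 → 0 °C; aq. NH4Cl
Reagents that add atoms: none
Why: Kinetic α'-deprotonation of the methyl ketone, O-phosphorylation and base-induced β-elimination of diethyl phosphate from enol phosphate 8 (enol phosphate route to terminal alkynes) should give the enyne, the hindered doubly allylic C6'–H being left alone at low temperature.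

Step 8
Reactants: 10 acetylene
Product: 11 (E)-1-bromo-2-iodoethene
Conditions: IBr, 48% aq. HBr, 0 °C
Reagents that add atoms: iodine monobromide (BrI)
Why: Electrophilic anti addition of iodine monobromide across acetylene through a bridged iodonium ion gives the E-dihaloethene.

Step 9
Reactants: 11 (E)-1-bromo-2-iodoethene; 12 ethynyltrimethylsilane
Product: 14 (E)-1-bromo-4-(trimethylsilyl)but-1-en-3-yne, via alkynylzinc bromide 13 (not isolated)
Conditions: 12, n-BuLi, THF, −78 °C; ZnBr2, 0 °C; then 11, Pd(PPh3)4 (cat.), 0 → 25 °C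
Reagents that add atoms: none
Why: Negishi alkynylzinc coupling in which zerovalent palladium inserts into the weaker C–I bond only, so that the bromide and the E geometry are kept.

Step 10
Reactants: 9 C13 silyloxy enyne; 14 (E)-1-bromo-4-(trimethylsilyl)but-1-en-3-yne; 15 trimethylaluminium
Product: 18 C18 silyl-capped trienyne, via dienylalane 16 (not isolated), via dienylzinc chloride 17 (not isolated)
Conditions: AlMe3 (2 equiv), Cp2ZrCl2 (0.3 equiv), (CH2Cl)2, 25 °C; evaporate; ZnCl2 (1 equiv), THF; 14, Pd2(dba)3 (cat.), P(2-furyl)3, DMF, 25 °C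
Reagents that add atoms: none
Why: Zirconium-catalysed syn methylalumination of the terminal alkyne places CH3 on C9' and the metal on C10' (9'E), and Negishi coupling of the derived zinc species with the E-bromoenyne forms C10'–C11' with retention at both partners.

Step 11
Reactants: 18 C18 silyl-capped trienyne
Product: 19 ε C18 trienyne with terminal C13'≡C14' alkyne
Conditions: K2CO3, MeOH, 25 °C
Reagents that add atoms: none
Why: Methoxide-induced protodesilylation of the alkynyl C–Si bond frees the terminal alkyne while the secondary silyl ether is untouched.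

Step 12
Reactants: 19 ε C18 trienyne; 15 trimethylaluminium; 11 (E)-1-bromo-2-iodoethene
Product: 22 ε C21 bromopentaene, via tetraenylalane 20 (not isolated), via tetraenylzinc chloride 21 (not isolated)
Conditions: AlMe3 (2 equiv), Cp2ZrCl2 (0.5 equiv), (CH2Cl)2, 25 °C; evaporate; ZnCl2 (1 equiv), THF; 11 (3 equiv), Pd(PPh3)4 (5 mol %), 0 → 25 °C, dark
Reagents that add atoms: none
Why: Cp2ZrCl2 and AlMe3 form a methylzirconium–aluminium species that adds CH3 and metal syn across the terminal C13'≡C14' bond, methyl to the internal C13' and the metal (aluminium after exchange) to C14', which gives alane 20 with the 13'E geometry. ZnCl2 then moves the alkenyl group to zinc (21), zerovalent palladium from Pd(PPh3)4 inserts into the C–I bond of 11, and transmetalation with reductive elimination forms C14'–C15' with retention at both alkenyl carbons. The closest known reaction type is zirconium-catalysed methylalumination of terminal enynes followed by palladium/zinc-mediated Negishi alkenyl–alkenyl coupling with 1,2-dihaloethenes, as used for retinoid and carotene polyenes. No ring is closed and no stereocentre is created; the two new E double bonds are fixed by the syn mode of carbometalation and by stereoretentive coupling. The step needs methyl delivery to the internal carbon, which the terminal alkyne secures, and coupling at iodine only, which the weaker C–I bond and the excess of 11 secure. The substrate offers the alane no Lewis-basic or acid-labile site other than the hindered allylic silyl ether, because the oxirane half is brought in only afterwards.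

Step 13
Reactants: 22 ε C21 bromopentaene
Product: 23 ε C21 pentaenyl pinacol boronate
Conditions: B2pin2, PdCl2(PPh3)2 (3 mol %), PPh3, KOPh, toluene, 50 °C, dark
Reagents that add atoms: bis(pinacolato)diboron (CC1(C)OB(OC1(C)C)B1OC(C)(C)C(C)(C)O1)
Why: Miyaura borylation of the alkenyl bromide (oxidative addition, boryl transfer from the phenoxide-activated diboron, reductive elimination) proceeds with retention of the 15E geometry.

**Part B – epoxy half**

Step 14
Reactants: 24 (4R,6R)-actinol
Product: 25 (4R,6R)-actinol tert-butyldimethylsilyl ether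
Conditions: TBSCl, imidazole, DMF, 25 °C
Reagents that add atoms: tert-butyldimethylsilyl chloride (CC(C)(C)[Si](C)(C)Cl)
Why: Silylation of the secondary alcohol protects the C3 oxygen through the enolate, hydride and oxidation chemistry that follows.

Step 15
Reactants: 25 (4R,6R)-actinol tert-butyldimethylsilyl ether
Product: 26 (4R)-silyloxy enol triflate
Conditions: LiN(i-Pr)2, THF, −78 °C; PhNTf2, −78 → 0 °C
Reagents that add atoms: N-phenylbis(trifluoromethanesulfonimide) (O=S(=O)(N(c1ccccc1)S(=O)(=O)C(F)(F)F)C(F)(F)F)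
Why: The ketone has a single enolisable position, so deprotonation and O-triflation of the lithium enolate give the tetrasubstituted enol triflate regiospecifically, erasing the methyl-bearing stereocentre on purpose and leaving C3 untouched.

Step 16
Reactants: 26 (4R)-silyloxy enol triflate
Product: 27 methyl (4R)-silyloxy cyclohexenecarboxylate
Conditions: Pd(OAc)2 (cat.), PPh3, CO (1 atm), MeOH, Et3N, DMF, 60 °C
Reagents that add atoms: carbon monoxide ([C-]#[O+]); methanol (CO)
Why: Palladium-catalysed methoxycarbonylation of the enol triflate (oxidative addition, CO insertion, methanolysis of the acylpalladium) installs C7.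

Step 17
Reactants: 27 methyl (4R)-silyloxy cyclohexenecarboxylate
Product: 28 (4R)-silyloxy cyclohexenylmethanol
Conditions: i-Bu2AlH (2.5 equiv), CH2Cl2, −78 → 0 °C; aq. potassium sodium tartrate
Reagents that add atoms: none
Why: 1,2-Reduction of the conjugated ester by the aluminium hydride gives the allylic alcohol needed to direct the epoxidation.

Step 18
Reactants: 28 (4R)-silyloxy cyclohexenylmethanol
Product: 29 anti epoxy alcohol
Conditions: Ti(Oi-Pr)4, D-(−)-diethyl tartrate, t-BuOOH, 4 Å MS, CH2Cl2, −20 °C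
Reagents that add atoms: tert-butyl hydroperoxide (CC(C)(C)OO)
Why: Sharpless asymmetric epoxidation, in which the titanium–D-(−)-tartrate complex delivers oxygen to the alkene face opposite the C3 silyloxy group (reagent control, expected to be matched with the steric bias of the ring), sets C5 and C6 with the oxirane anti to the C3 oxygen as in the (5R,6S) target.

Step 19
Reactants: 29 anti epoxy alcohol
Product: 30 epoxy aldehyde
Conditions: (n-Pr4N)RuO4 (5 mol %), NMO, 4 Å MS, CH2Cl2, 25 °C
Reagents that add atoms: none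
Why: Perruthenate-catalysed alcohol oxidation under neutral, water-free conditions gives the α,β-epoxy aldehyde without opening the oxirane.

Step 20
Reactants: 30 epoxy aldehyde; 31 triethyl 3-methyl-4-phosphonocrotonate
Product: 32 C15 epoxy dienoate
Conditions: 31, LiN(SiMe3)2, THF, −78 °C; then 30, −78 → 0 °C
Reagents that add atoms: none
Why: Horner–Wadsworth–Emmons olefination with the vinylogous phosphonoacetate forms C7=C8 with E selectivity under basic conditions that the tetrasubstituted oxirane tolerates, the 9E isomer being expected to dominate and to be purified here or at the next stage.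

Step 21
Reactants: 32 C15 epoxy dienoate
Product: 33 C15 epoxy dienol
Conditions: i-Bu2AlH, CH2Cl2, −78 °C; aq. potassium sodium tartrate
Reagents that add atoms: none
Why: Low-temperature aluminium hydride reduction takes the dienoate to the allylic alcohol without touching the vinyl oxirane.

Step 22
Reactants: 33 C15 epoxy dienol
Product: 34 C15 epoxy dienal
Conditions: MnO2, CH2Cl2, 25 °C
Reagents that add atoms: none
Why: Heterogeneous MnO2 oxidation is selective for allylic alcohols and neutral, so the dienal should form without acid contact of the oxirane.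

Step 23
Reactants: 35 propargyl alcohol; 15 trimethylaluminium
Product: 37 (E)-3-iodo-2-methylprop-2-en-1-ol, via alkenylalane 36 (not isolated)
Conditions: AlMe3 (3 equiv), Cp2ZrCl2 (0.25 equiv), CH2Cl2, 0 → 25 °C; I2, THF, −30 → 0 °C
Reagents that add atoms: iodine (II)
Why: Zirconium-catalysed syn methylalumination of the propargylic alcohol (as its aluminium alkoxide) followed by iodinolysis of the C–Al bond with retention gives the E-iodoalkene.

Step 24
Reactants: 37 (E)-3-iodo-2-methylprop-2-en-1-ol
Product: 38 (E)-3-bromo-1-iodo-2-methylprop-1-ene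
Conditions: CBr4, PPh3, CH2Cl2, 0 °C
Reagents that add atoms: carbon tetrabromide (BrC(Br)(Br)Br)
Why: Appel bromination converts the primary allylic alcohol into the bromide under neutral conditions without allylic transposition.

Step 25
Reactants: 38 (E)-3-bromo-1-iodo-2-methylprop-1-ene
Product: 39 diethyl (E)-(3-iodo-2-methylallyl)phosphonate
Conditions: P(OEt)3, neat, 100 °C
Reagents that add atoms: triethyl phosphite (CCOP(OCC)OCC)
Why: Michaelis–Arbuzov reaction of the primary allylic bromide gives the phosphonate, the vinyl iodide being inert to the phosphite in the absence of a metal catalyst.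

Step 26
Reactants: 34 C15 epoxy dienal; 39 diethyl (E)-(3-iodo-2-methylallyl)phosphonate
Product: 40 epoxy C19 tetraenyl iodide
Conditions: 39, NaN(SiMe3)2, THF, −78 °C; then 34, −78 → 0 °C, dark
Reagents that add atoms: none
Why: Horner–Wadsworth–Emmons olefination of the dienal with the allylic phosphonate anion forms C11=C12 with E selectivity, while the amide base at low temperature leaves the vinyl iodide and the oxirane intact.

**Part C – union and end game**

Step 27
Reactants: 23 ε C21 pentaenyl pinacol boronate; 40 epoxy C19 tetraenyl iodide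
Product: 41 lutein 5,6-epoxide bis(tert-butyldimethylsilyl) ether
Conditions: Pd(PPh3)4 (5 mol %), TlOEt, THF/H2O, 25 °C, dark
Reagents that add atoms: none
Why: Suzuki–Miyaura coupling, in which zerovalent palladium inserts into the alkenyl C–I bond, the ethoxide-activated boronate transmetalates and reductive elimination forms C14–C15 with retention at both alkenyl carbons, runs at room temperature under basic conditions that preserve the oxirane.

Step 28
Reactants: 41 lutein 5,6-epoxide bis(tert-butyldimethylsilyl) ether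
Product: 42 (3S,5R,6S,3'R,6'R)-lutein 5,6-epoxide
Conditions: n-Bu4NF, THF, 0 → 25 °C, dark
Reagents that add atoms: none
Why: Fluoride cleaves both Si–O bonds under non-acidic conditions, which avoids the acid-induced rearrangement of the 5,6-epoxide to the 5,8-furanoid oxide.

Step 29
Reactants: 42 (3S,5R,6S,3'R,6'R)-lutein 5,6-epoxide; 43 palmitic anhydride
Product: 44 lutein 5,6-epoxide dipalmitate (CNP0344034.1)
Conditions: 43 (3 equiv), DMAP (cat.), Et3N, CH2Cl2, 25 °C, argon, dark
Reagents that add atoms: none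
Why: DMAP-catalysed acyl transfer from the anhydride should esterify both secondary hydroxyls under buffered basic conditions, again keeping acid away from the oxirane.

**Compound list**

1 | (E)-α-ionone, racemic | CC(=O)/C=C/C1C(C)=CCCC1(C)C | starting material
2 | α-ionone ethylene ketal, racemic: 2-methyl-2-[(E)-2-(2,6,6-trimethylcyclohex-2-en-1-yl)ethenyl]-1,3-dioxolane | CC1(/C=C/C2C(C)=CCCC2(C)C)OCCO1 | intermediate
3 | 3-oxo-α-ionone ethylene ketal, racemic: 4-[(E)-2-(2-methyl-1,3-dioxolan-2-yl)ethenyl]-3,5,5-trimethylcyclohex-2-en-1-one | CC1(/C=C/C2C(C)=CC(=O)CC2(C)C)OCCO1 | intermediate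
4 | trans-3-hydroxy-α-ionone ethylene ketal, racemate (3R,6R plus 3S,6S, both enantiomers written) | CC1(/C=C/[C@H]2C(C)=C[C@H](O)CC2(C)C)OCCO1.CC1(/C=C/[C@@H]2C(C)=C[C@@H](O)CC2(C)C)OCCO1 | intermediate
5 | (3R,6R)-3-hydroxy-α-ionone ethylene ketal: (1R,4R)-4-[(E)-2-(2-methyl-1,3-dioxolan-2-yl)ethenyl]-3,5,5-trimethylcyclohex-2-en-1-ol | CC1(/C=C/[C@H]2C(C)=C[C@H](O)CC2(C)C)OCCO1 | intermediate
6 | (3R,6R)-3-(tert-butyldimethylsilyloxy)-α-ionone ethylene ketal | CC1(/C=C/[C@H]2C(C)=C[C@H](O[Si](C)(C)C(C)(C)C)CC2(C)C)OCCO1 | intermediate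
7 | (3R,6R)-3-(tert-butyldimethylsilyloxy)-α-ionone: (E)-4-[(1R,4R)-4-silyloxy-2,6,6-trimethylcyclohex-2-en-1-yl]but-3-en-2-one | CC(=O)/C=C/[C@H]1C(C)=C[C@H](O[Si](C)(C)C(C)(C)C)CC1(C)C | intermediate
8 | diethyl dienyl phosphate (enol phosphate of 7) | C=C(OP(=O)(OCC)OCC)/C=C/[C@H]1C(C)=C[C@H](O[Si](C)(C)C(C)(C)C)CC1(C)C | intermediate
9 | C13 silyloxy enyne: tert-butyl{[(1R,4R)-4-[(E)-but-1-en-3-yn-1-yl]-3,5,5-trimethylcyclohex-2-en-1-yl]oxy}dimethylsilane | C#C/C=C/[C@H]1C(C)=C[C@H](O[Si](C)(C)C(C)(C)C)CC1(C)C | intermediate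
10 | acetylene | C#C | starting material
11 | (E)-1-bromo-2-iodoethene | Br/C=C/I | intermediate
12 | ethynyltrimethylsilane | C#C[Si](C)(C)C | starting material
13 | [(trimethylsilyl)ethynyl]zinc bromide | C[Si](C)(C)C#C[Zn]Br | intermediate
14 | (E)-1-bromo-4-(trimethylsilyl)but-1-en-3-yne | Br/C=C/C#C[Si](C)(C)C | intermediate
15 | trimethylaluminium | C[Al](C)C | starting material
16 | (1E,3E)-dienyl(dimethyl)alane from 9 (Al on C10', CH3 on C9') | C[Al](C)/C=C(C)/C=C/[C@H]1C(C)=C[C@H](O[Si](C)(C)C(C)(C)C)CC1(C)C | intermediate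
17 | (1E,3E)-dienylzinc chloride from 16 | Cl[Zn]/C=C(C)/C=C/[C@H]1C(C)=C[C@H](O[Si](C)(C)C(C)(C)C)CC1(C)C | intermediate
18 | C18 silyl-capped trienyne: (1R,4R)-1-silyloxy-4-[(1E,3E,5E)-3-methyl-8-(trimethylsilyl)octa-1,3,5-trien-7-yn-1-yl]-3,5,5-trimethylcyclohex-2-ene | C[Si](C)(C)C#C/C=C/C=C(C)/C=C/[C@H]1C(C)=C[C@H](O[Si](C)(C)C(C)(C)C)CC1(C)C | intermediate
19 | ε C18 trienyne: tert-butyl{[(1R,4R)-4-[(1E,3E,5E)-3-methylocta-1,3,5-trien-7-yn-1-yl]-3,5,5-trimethylcyclohex-2-en-1-yl]oxy}dimethylsilane | C#C/C=C/C=C(C)/C=C/[C@H]1C(C)=C[C@H](O[Si](C)(C)C(C)(C)C)CC1(C)C | intermediate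
20 | tetraenyl(dimethyl)alane from 19 (Al on C14', CH3 on C13') | C[Al](C)/C=C(C)/C=C/C=C(C)/C=C/[C@H]1C(C)=C[C@H](O[Si](C)(C)C(C)(C)C)CC1(C)C | intermediate
21 | tetraenylzinc chloride from 20 | Cl[Zn]/C=C(C)/C=C/C=C(C)/C=C/[C@H]1C(C)=C[C@H](O[Si](C)(C)C(C)(C)C)CC1(C)C | intermediate
22 | ε C21 bromopentaene: {[(1R,4R)-4-[(1E,3E,5E,7E,9E)-10-bromo-3,7-dimethyldeca-1,3,5,7,9-pentaen-1-yl]-3,5,5-trimethylcyclohex-2-en-1-yl]oxy}(tert-butyl)dimethylsilane | Br/C=C/C=C(C)/C=C/C=C(C)/C=C/[C@H]1C(C)=C[C@H](O[Si](C)(C)C(C)(C)C)CC1(C)C | intermediate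
23 | ε C21 pentaenyl pinacol boronate (Bpin on C15 in place of Br) | CC1(C)OB(/C=C/C=C(C)/C=C/C=C(C)/C=C/[C@H]2C(C)=C[C@H](O[Si](C)(C)C(C)(C)C)CC2(C)C)OC1(C)C | intermediate
24 | (4R,6R)-actinol: (4R,6R)-4-hydroxy-2,2,6-trimethylcyclohexan-1-one | C[C@@H]1C[C@@H](O)CC(C)(C)C1=O | starting material
25 | (4R,6R)-4-(tert-butyldimethylsilyloxy)-2,2,6-trimethylcyclohexan-1-one | C[C@@H]1C[C@@H](O[Si](C)(C)C(C)(C)C)CC(C)(C)C1=O | intermediate
26 | (4R)-4-(tert-butyldimethylsilyloxy)-2,6,6-trimethylcyclohex-1-en-1-yl trifluoromethanesulfonate | CC1=C(OS(=O)(=O)C(F)(F)F)C(C)(C)C[C@H](O[Si](C)(C)C(C)(C)C)C1 | intermediate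
27 | methyl (4R)-4-(tert-butyldimethylsilyloxy)-2,6,6-trimethylcyclohex-1-ene-1-carboxylate | CC1=C(C(=O)OC)C(C)(C)C[C@H](O[Si](C)(C)C(C)(C)C)C1 | intermediate
28 | [(4R)-4-(tert-butyldimethylsilyloxy)-2,6,6-trimethylcyclohex-1-en-1-yl]methanol | CC1=C(CO)C(C)(C)C[C@H](O[Si](C)(C)C(C)(C)C)C1 | intermediate
29 | [(1R,4S,6R)-4-(tert-butyldimethylsilyloxy)-2,2,6-trimethyl-7-oxabicyclo[4.1.0]heptan-1-yl]methanol (oxirane anti to the silyloxy group) | CC(C)(C)[Si](C)(C)O[C@H]1CC(C)(C)[C@]2(CO)O[C@]2(C)C1 | intermediate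
30 | (1S,4S,6R)-4-(tert-butyldimethylsilyloxy)-2,2,6-trimethyl-7-oxabicyclo[4.1.0]heptane-1-carbaldehyde | CC(C)(C)[Si](C)(C)O[C@H]1CC(C)(C)[C@]2(C=O)O[C@]2(C)C1 | intermediate
31 | triethyl 3-methyl-4-phosphonocrotonate: ethyl (E)-4-(diethoxyphosphoryl)-3-methylbut-2-enoate | CCOC(=O)/C=C(\C)CP(=O)(OCC)OCC | starting material
32 | C15 epoxy dienoate: ethyl (2E,4E)-5-[(1S,4S,6R)-4-silyloxy-2,2,6-trimethyl-7-oxabicyclo[4.1.0]heptan-1-yl]-3-methylpenta-2,4-dienoate | CC(C)(C)[Si](C)(C)O[C@H]1CC(C)(C)[C@]2(/C=C/C(C)=C/C(=O)OCC)O[C@]2(C)C1 | intermediate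
33 | C15 epoxy dienol: (2E,4E)-5-[(1S,4S,6R)-4-silyloxy-2,2,6-trimethyl-7-oxabicyclo[4.1.0]heptan-1-yl]-3-methylpenta-2,4-dien-1-ol | CC(C)(C)[Si](C)(C)O[C@H]1CC(C)(C)[C@]2(/C=C/C(C)=C/CO)O[C@]2(C)C1 | intermediate
34 | C15 epoxy dienal: (2E,4E)-5-[(1S,4S,6R)-4-silyloxy-2,2,6-trimethyl-7-oxabicyclo[4.1.0]heptan-1-yl]-3-methylpenta-2,4-dienal | CC(C)(C)[Si](C)(C)O[C@H]1CC(C)(C)[C@]2(/C=C/C(C)=C/C=O)O[C@]2(C)C1 | intermediate
35 | propargyl alcohol | C#CCO | starting material
36 | (E)-alkenyl(dimethyl)alane dimethylaluminium alkoxide from 35 | C[Al](C)/C=C(\C)CO[Al](C)C | intermediate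
37 | (E)-3-iodo-2-methylprop-2-en-1-ol | OC/C(C)=C/I | intermediate
38 | (E)-3-bromo-1-iodo-2-methylprop-1-ene | BrC/C(C)=C/I | intermediate
39 | diethyl [(E)-3-iodo-2-methylprop-2-en-1-yl]phosphonate | CCOP(=O)(OCC)C/C(C)=C/I | intermediate
40 | epoxy C19 tetraenyl iodide: (1S,4S,6R)-1-[(1E,3E,5E,7E)-8-iodo-3,7-dimethylocta-1,3,5,7-tetraen-1-yl]-4-silyloxy-2,2,6-trimethyl-7-oxabicyclo[4.1.0]heptane | CC(C)(C)[Si](C)(C)O[C@H]1CC(C)(C)[C@]2(/C=C/C(C)=C/C=C/C(C)=C/I)O[C@]2(C)C1 | intermediate
41 | (3S,5R,6S,3'R,6'R)-5,6-epoxy-5,6-dihydro-β,ε-carotene-3,3'-diol bis(tert-butyldimethylsilyl) ether | CC(C)(C)[Si](C)(C)O[C@H]1CC(C)(C)[C@]2(/C=C/C(C)=C/C=C/C(C)=C/C=C/C=C(C)/C=C/C=C(C)/C=C/[C@H]3C(C)=C[C@H](O[Si](C)(C)C(C)(C)C)CC3(C)C)O[C@]2(C)C1 | intermediate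
42 | (3S,5R,6S,3'R,6'R)-lutein 5,6-epoxide | O[C@H]1CC(C)(C)[C@]2(/C=C/C(C)=C/C=C/C(C)=C/C=C/C=C(C)/C=C/C=C(C)/C=C/[C@H]3C(C)=C[C@H](O)CC3(C)C)O[C@]2(C)C1 | intermediate
43 | palmitic anhydride | CCCCCCCCCCCCCCCC(=O)OC(=O)CCCCCCCCCCCCCCC | starting material
44 | (3S,5R,6S,3'R,6'R)-5,6-epoxy-5,6-dihydro-β,ε-carotene-3,3'-diyl dihexadecanoate (CNP0344034.1) | CCCCCCCCCCCCCCCC(=O)O[C@H]1CC(C)(C)[C@]2(/C=C/C(C)=C/C=C/C(C)=C/C=C/C=C(C)/C=C/C=C(C)/C=C/[C@H]3C(C)=C[C@H](OC(=O)CCCCCCCCCCCCCCC)CC3(C)C)O[C@]2(C)C1 | target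

**Totals**

Total step count: 29.
Longest linear sequence: 14 steps (steps 1–7, 10–13, 27–29, from α-ionone).

**Steps most likely to fail**

1. Step 3 – hydride delivery from the wrong face, so that the cis alcohol dominates. Fallback, setting out from 3: Luche reduction (NaBH4, CeCl3·7H2O, MeOH), or collection of the cis material from the borohydride run, gives racemic cis-3-hydroxy-α-ionone ethylene ketal F1. A Mitsunobu reaction (4-nitrobenzoic acid, PPh3, DIAD, THF) inverts C3' and gives the racemic trans 4-nitrobenzoate F2, and K2CO3/MeOH methanolysis comes back to the route at 4.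

2. Step 4 – insufficient discrimination between the enantiomers by the enzyme, or acylation in the opposite sense. Fallback, setting out from 4: esterification with (S)-O-methylmandelic acid (DCC, DMAP, CH2Cl2) gives two diastereomeric esters, the (3R,6R)-ketal (S)-O-methylmandelate F3 and the (3S,6S)-ketal (S)-O-methylmandelate F4. They are separated by chromatography or crystallisation, and K2CO3/MeOH on F3 comes back to the route at 5.

3. Step 26 – sluggish elimination from the weakly stabilised phosphonate adduct, competing γ-deprotonation of the dienal and erosion of E selectivity at C11=C12. Fallback, setting out from 38 and 34: substitution of 38 with 1-phenyl-1H-tetrazole-5-thiol (K2CO3, acetone) gives the allylic tetrazolyl sulfide F5. Oxidation with H2O2 and (NH4)6Mo7O24 in EtOH gives the allylic tetrazolyl sulfone F6, and Julia–Kocienski olefination (KN(SiMe3)2, THF, −78 °C, then 34) comes back to the route at 40.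

**Further compounds**

F1 | step 3 | cis-3-hydroxy-α-ionone ethylene ketal, racemate (3S,6R plus 3R,6S) | CC1(/C=C/[C@H]2C(C)=C[C@@H](O)CC2(C)C)OCCO1.CC1(/C=C/[C@@H]2C(C)=C[C@H](O)CC2(C)C)OCCO1
F2 | step 3 | trans-3-(4-nitrobenzoyloxy)-α-ionone ethylene ketal, racemate | CC1(/C=C/[C@H]2C(C)=C[C@H](OC(=O)c3ccc(cc3)[N+](=O)[O-])CC2(C)C)OCCO1.CC1(/C=C/[C@@H]2C(C)=C[C@@H](OC(=O)c3ccc(cc3)[N+](=O)[O-])CC2(C)C)OCCO1
F3 | step 4 | (3R,6R)-3-hydroxy-α-ionone ethylene ketal (S)-methoxy(phenyl)acetate | CC1(/C=C/[C@H]2C(C)=C[C@H](OC(=O)[C@@H](OC)c3ccccc3)CC2(C)C)OCCO1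
F4 | step 4 | (3S,6S)-3-hydroxy-α-ionone ethylene ketal (S)-methoxy(phenyl)acetate | CC1(/C=C/[C@@H]2C(C)=C[C@@H](OC(=O)[C@@H](OC)c3ccccc3)CC2(C)C)OCCO1
F5 | step 26 | 5-{[(E)-3-iodo-2-methylprop-2-en-1-yl]sulfanyl}-1-phenyl-1H-tetrazole | I/C=C(C)/CSc1nnnn1-c1ccccc1
F6 | step 26 | 5-{[(E)-3-iodo-2-methylprop-2-en-1-yl]sulfonyl}-1-phenyl-1H-tetrazole | I/C=C(C)/CS(=O)(=O)c1nnnn1-c1ccccc1
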